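**Retrosynthetic overview**

1. Isoflavanone numbering is used (ring C = O1, C2, C3, C4 fused to ring A at C4a/C8a; ring B = the benzene ring of the chromene). The plan rests on ring C: C2 is a CH2 held between O1, the ring A oxygen, and the only stereocentre, C3. Cutting C2-C3 sends C2 back to the methyl of an ortho methoxy group on ring A and C3 to a rhodium carbene, i.e. diazoketone 15. Ring C is closed last by enantioselective C-H insertion.
2. 15 comes from diazo transfer onto deoxybenzoin 14. 14 comes from the C4-C4a bond between aryllithium 12 (silylated 3,5-dimethoxyphenol, lithiated between its methoxy groups) and Weinreb amide 9.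
3. 9 comes from cyclohexane-1,3-dione and prenal (pyran ring by Knoevenagel/oxa-6π closure), C-alkylation with bromoacetamide 5, and aromatisation of the carbocycle to ring B.
4. End game: BCl3 removes the ketone-chelated C5 methyl ether, then buffered fluoride removes both silyl groups.
5. Ring order: pyran ring of the chromene, ring B (by aromatisation), ring A (bought), ring C (key step).

Key step: step 7

Assumption: the sense of induction of Rh2(S-PTTL)4 on this substrate is not known in advance; the route is written with this catalyst giving (R)-16, and if the opposite carbene face is preferred the mirror-image catalyst Rh2(R-PTTL)4 is used with nothing else changed.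

**Route**

Step 1
Reactants: 1 cyclohexane-1,3-dione; 2 prenal (3-methylbut-2-enal)
Product: 4 2,2-dimethyl-2,6,7,8-tetrahydro-5H-chromen-5-one, via oxatriene 3 (not isolated)
Conditions: ethylenediammonium diacetate (10 mol%), MeOH, rt to 50 °C
Reagents that add atoms: none
Why: Knoevenagel condensation gives the 2-alkylidene dione 3, a 1-oxatriene that closes by oxa-6π electrocyclisation to the 2H-pyran (formal [3+3] annulation).

Step 2
Reactants: 4 2,2-dimethyl-2,6,7,8-tetrahydro-5H-chromen-5-one; 5 2-bromo-N-methoxy-N-methylacetamide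
Product: 7 rac-2-(2,2-dimethyl-5-oxo-5,6,7,8-tetrahydro-2H-chromen-6-yl)-N-methoxy-N-methylacetamide, via lithium dienolate 6 (not isolated)
Conditions: LiN(iPr)2, THF, −78 °C; then 5, DMPU, −78 to −20 °C
Reagents that add atoms: none
Why: Kinetic deprotonation of the vinylogous ester at the alpha-prime carbon C6 (Stork–Danheiser regiochemistry) and SN2 alkylation by the alpha-bromo amide place the two-carbon arm, already at the Weinreb amide level, on the future C6 of ring B; the new stereocentre is racemic and is erased in step 3.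

Step 3
Reactants: 7 rac-2-(2,2-dimethyl-5-oxo-5,6,7,8-tetrahydro-2H-chromen-6-yl)-N-methoxy-N-methylacetamide
Product: 9 2-[5-(tert-butyldimethylsilyloxy)-2,2-dimethyl-2H-chromen-6-yl]-N-methoxy-N-methylacetamide, via silyl dienol ether 8 (not isolated)
Conditions: TBSOTf, Et3N, CH2Cl2, 0 °C; crude 8, then DDQ, 2,4,6-collidine, benzene, 0 °C to rt
Reagents that add atoms: tert-butyldimethylsilyl trifluoromethanesulfonate (TBSOTf), CC(C)(C)[Si](C)(C)OS(=O)(=O)C(F)(F)F
Why: Soft enolisation of the ketone gives a silyloxycyclohexadiene, which DDQ dehydrogenates (hydride abstraction at C7, proton loss at C8) to the aromatic ring with the silyl group kept, so the hindered ring B silyl ether is installed without a separate phenol silylation and without lactonisation onto the side chain.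

Step 4
Reactants: 10 3,5-dimethoxyphenol
Product: 11 (3,5-dimethoxyphenoxy)triisopropylsilane
Conditions: TIPSCl, imidazole, DMF, rt
Reagents that add atoms: triisopropylsilyl chloride (TIPSCl), CC(C)[Si](Cl)(C(C)C)C(C)C
Why: Standard phenol silylation; the bulky triisopropylsilyl group is chosen for ring A because it blocks lithiation next to the silyloxy group, does not migrate from oxygen to carbon, and withstands the amidine base of step 6.

Step 5
Reactants: 11 (3,5-dimethoxyphenoxy)triisopropylsilane; 9 2-[5-(tert-butyldimethylsilyloxy)-2,2-dimethyl-2H-chromen-6-yl]-N-methoxy-N-methylacetamide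
Product: 14 2-[5-(tert-butyldimethylsilyloxy)-2,2-dimethyl-2H-chromen-6-yl]-1-[2,6-dimethoxy-4-(triisopropylsilyloxy)phenyl]ethanone, via aryllithium 12 (not isolated), via tetrahedral lithium adduct 13 (not isolated)
Conditions: 11 (slight excess), n-BuLi, THF, 0 °C to rt; then 9, −78 to 0 °C; aq NH4Cl
Reagents that add atoms: none
Why: Directed ortho-metalation occurs at the carbon flanked by two methoxy groups, and the aryllithium acylates the Weinreb amide, whose chelated adduct 13 blocks a second addition and releases the ketone only on work-up.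

Step 6
Reactants: 14 2-[5-(tert-butyldimethylsilyloxy)-2,2-dimethyl-2H-chromen-6-yl]-1-[2,6-dimethoxy-4-(triisopropylsilyloxy)phenyl]ethanone
Product: 15 2-diazo-2-[5-(tert-butyldimethylsilyloxy)-2,2-dimethyl-2H-chromen-6-yl]-1-[2,6-dimethoxy-4-(triisopropylsilyloxy)phenyl]ethanone
Conditions: p-ABSA, DBU, MeCN, 0 °C to rt
Reagents that add atoms: 4-acetamidobenzenesulfonyl azide (p-ABSA), CC(=O)Nc1ccc(cc1)S(=O)(=O)N=[N+]=[N-]
Why: Regitz diazo transfer: the methylene between ring B and the carbonyl is acidic enough for DBU, and its enolate attacks the terminal nitrogen of the sulfonyl azide and loses the sulfonamide to leave the alpha-aryl-alpha-diazo ketone.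

Step 7
Reactants: 15 2-diazo-2-[5-(tert-butyldimethylsilyloxy)-2,2-dimethyl-2H-chromen-6-yl]-1-[2,6-dimethoxy-4-(triisopropylsilyloxy)phenyl]ethanone
Product: 16 (R)-3-[5-(tert-butyldimethylsilyloxy)-2,2-dimethyl-2H-chromen-6-yl]-5-methoxy-7-(triisopropylsilyloxy)chroman-4-one
Conditions: Rh2(S-PTTL)4 (2 mol%), 4 Å MS, toluene, −20 °C to rt, slow addition of 15 at high dilution
Reagents that add atoms: none
Why: Rh2(S-PTTL)4 is attacked by the diazo carbon of 15, N2 leaves, and the electrophilic carbene at the future C3, tempered by ring B as donor and the aroyl group as acceptor and free of beta hydrogens, takes up a C-H bond of an ortho methoxy group through a concerted, asynchronous three-centre transition state that forms C2-C3 and C3-H and releases the catalyst. The closest known reaction types are the intramolecular C-H insertion of ortho-alkoxyaryl diazoketones to chroman-4-ones under chiral divalent rhodium carboxylates, the Rh2(PTTL)4-catalysed cyclisation of alpha-aryl-alpha-diazo ketones, and carbene insertion into methyl ether C-H bonds. Ring C closes as a six-membered ring by 1,6-insertion (carbene carbon, C4, C4a, C8a, O1, methyl carbon): the 2,6-disubstituted aroyl ring is twisted out of the carbonyl plane, so one methoxy group sits over each face of the carbene and its oxygen-activated C-H bonds are the only ones in reach. C3 is the only new stereocentre and is set by the catalyst, whose phthalimido walls fix how the aryl and acyl arms lie on rhodium and so which carbene face meets the C-H bond; no base is present, so the acidic C3-H is not scrambled afterwards. The step needs chemoselectivity for methoxy C-H insertion over oxonium ylide formation with methyl shift, Wolff rearrangement, attack on a silicon-bound methyl group, and intermolecular cyclopropanation of the chromene alkene; two equivalent methoxy groups, a ring B oxygen that carries only a silyl group, reversible ylide formation at a methyl ether, a dry non-coordinating solvent, and slow addition at high dilution should secure it.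

Step 8
Reactants: 16 (R)-3-[5-(tert-butyldimethylsilyloxy)-2,2-dimethyl-2H-chromen-6-yl]-5-methoxy-7-(triisopropylsilyloxy)chroman-4-one
Product: 18 (R)-3-[5-(tert-butyldimethylsilyloxy)-2,2-dimethyl-2H-chromen-6-yl]-5-hydroxy-7-(triisopropylsilyloxy)chroman-4-one, via dichloroboron chelate 17 (not isolated)
Conditions: BCl3 (1.2 equiv), CH2Cl2, −78 to −30 °C; then aq NaHCO3
Reagents that add atoms: none
Why: BCl3 binds the C4 ketone oxygen and the peri C5 methoxy oxygen in a six-membered chelate and chloride removes only that methyl group (chelation-directed ether cleavage), while the low temperature and absence of base protect C3 and the chromene and the silyl ethers on non-chelating oxygens are left.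

Step 9
Reactants: 18 (R)-3-[5-(tert-butyldimethylsilyloxy)-2,2-dimethyl-2H-chromen-6-yl]-5-hydroxy-7-(triisopropylsilyloxy)chroman-4-one
Product: 19 (R)-5,7-dihydroxy-3-(5-hydroxy-2,2-dimethyl-2H-chromen-6-yl)chroman-4-one (target)
Conditions: Bu4NF, AcOH (1:1.2), THF, 0 °C
Reagents that add atoms: none
Why: Fluoride cleaves both aryl silyl ethers, and acetic acid protonates the phenoxides as they form so that the enolisable C3 centre never meets a base.

**Compound list**

1 | cyclohexane-1,3-dione | O=C1CCCC(=O)C1 | starting material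
2 | prenal (3-methylbut-2-enal) | CC(C)=CC=O | starting material
3 | 2-(3-methylbut-2-en-1-ylidene)cyclohexane-1,3-dione (oxatriene, not isolated) | CC(C)=CC=C1C(=O)CCCC1=O | intermediate
4 | 2,2-dimethyl-2,6,7,8-tetrahydro-5H-chromen-5-one | CC1(C)C=CC2=C(O1)CCCC2=O | intermediate
5 | 2-bromo-N-methoxy-N-methylacetamide | CON(C)C(=O)CBr | starting material
6 | lithium dienolate of 4 (lithium 2,2-dimethyl-7,8-dihydro-2H-chromen-5-olate, not isolated) | CC1(C)C=CC2=C(O1)CCC=C2O[Li] | intermediate
7 | rac-2-(2,2-dimethyl-5-oxo-5,6,7,8-tetrahydro-2H-chromen-6-yl)-N-methoxy-N-methylacetamide | CC1(C)C=CC2=C(O1)CCC(CC(=O)N(C)OC)C2=O | intermediate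
8 | 2-[5-(tert-butyldimethylsilyloxy)-2,2-dimethyl-7,8-dihydro-2H-chromen-6-yl]-N-methoxy-N-methylacetamide (silyl dienol ether, not isolated) | CC1(C)C=CC2=C(O1)CCC(CC(=O)N(C)OC)=C2O[Si](C)(C)C(C)(C)C | intermediate
9 | 2-[5-(tert-butyldimethylsilyloxy)-2,2-dimethyl-2H-chromen-6-yl]-N-methoxy-N-methylacetamide | CC1(C)C=Cc2c(O1)ccc(CC(=O)N(C)OC)c2O[Si](C)(C)C(C)(C)C | intermediate
10 | 3,5-dimethoxyphenol | COc1cc(O)cc(OC)c1 | starting material
11 | (3,5-dimethoxyphenoxy)triisopropylsilane | COc1cc(OC)cc(O[Si](C(C)C)(C(C)C)C(C)C)c1 | intermediate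
12 | [2,6-dimethoxy-4-(triisopropylsilyloxy)phenyl]lithium (not isolated) | [Li]c1c(OC)cc(O[Si](C(C)C)(C(C)C)C(C)C)cc1OC | intermediate
13 | rac-lithium alkoxide adduct of 12 to the amide carbonyl of 9 (not isolated) | CC1(C)C=Cc2c(O1)ccc(CC(O[Li])(N(C)OC)c3c(OC)cc(O[Si](C(C)C)(C(C)C)C(C)C)cc3OC)c2O[Si](C)(C)C(C)(C)C | intermediate
14 | 2-[5-(tert-butyldimethylsilyloxy)-2,2-dimethyl-2H-chromen-6-yl]-1-[2,6-dimethoxy-4-(triisopropylsilyloxy)phenyl]ethanone | CC1(C)C=Cc2c(O1)ccc(CC(=O)c3c(OC)cc(O[Si](C(C)C)(C(C)C)C(C)C)cc3OC)c2O[Si](C)(C)C(C)(C)C | intermediate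
15 | 2-diazo-2-[5-(tert-butyldimethylsilyloxy)-2,2-dimethyl-2H-chromen-6-yl]-1-[2,6-dimethoxy-4-(triisopropylsilyloxy)phenyl]ethanone | CC1(C)C=Cc2c(O1)ccc(C(=[N+]=[N-])C(=O)c3c(OC)cc(O[Si](C(C)C)(C(C)C)C(C)C)cc3OC)c2O[Si](C)(C)C(C)(C)C | intermediate
16 | (R)-3-[5-(tert-butyldimethylsilyloxy)-2,2-dimethyl-2H-chromen-6-yl]-5-methoxy-7-(triisopropylsilyloxy)chroman-4-one | CC1(C)C=Cc2c(ccc([C@@H]3COc4cc(O[Si](C(C)C)(C(C)C)C(C)C)cc(OC)c4C3=O)c2O[Si](C)(C)C(C)(C)C)O1 | intermediate
17 | (R)-5-(dichloroboryloxy) chelate of 16 after loss of the C5 methyl group (not isolated) | CC1(C)C=Cc2c(ccc([C@@H]3COc4cc(O[Si](C(C)C)(C(C)C)C(C)C)cc(OB(Cl)Cl)c4C3=O)c2O[Si](C)(C)C(C)(C)C)O1 | intermediate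
18 | (R)-3-[5-(tert-butyldimethylsilyloxy)-2,2-dimethyl-2H-chromen-6-yl]-5-hydroxy-7-(triisopropylsilyloxy)chroman-4-one | CC1(C)C=Cc2c(ccc([C@@H]3COc4cc(O[Si](C(C)C)(C(C)C)C(C)C)cc(O)c4C3=O)c2O[Si](C)(C)C(C)(C)C)O1 | intermediate
19 | (R)-5,7-dihydroxy-3-(5-hydroxy-2,2-dimethyl-2H-chromen-6-yl)chroman-4-one | CC1(C)C=Cc2c(ccc([C@@H]3COc4cc(O)cc(O)c4C3=O)c2O)O1 | target

**Count and risks**

Total steps: 9. Longest linear sequence: 8 steps (1, 2, 3, 5, 6, 7, 8, 9) from cyclohexane-1,3-dione; step 4 is a one-step branch.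

Step 7 (highest risk). The carbene may be diverted before it inserts: the methoxy oxygen can add to give a five-membered oxonium ylide that ends in methyl shift or demethylation to a benzofuranone, or the catalyst pocket may not distinguish the two carbene faces well enough. The fallback uses known chemistry, sets out from 14 and returns at 16. Ketone-directed mono-demethylation of 14 (BCl3, CH2Cl2, −78 °C) should give 2-[5-(tert-butyldimethylsilyloxy)-2,2-dimethyl-2H-chromen-6-yl]-1-[2-hydroxy-6-methoxy-4-(triisopropylsilyloxy)phenyl]ethanone F1. Condensation with Me2NCH(OMe)2 (toluene, 80 °C) should close it to the isoflavone 3-[5-(tert-butyldimethylsilyloxy)-2,2-dimethyl-2H-chromen-6-yl]-5-methoxy-7-(triisopropylsilyloxy)-4H-chromen-4-one F2. Asymmetric transfer hydrogenation (RuCl(p-cymene)[TsDPEN], the ligand enantiomer that leads to 3R, HCO2H/Et3N, EtOAc, 40 °C) reduces the enone C=C and then the ketone with dynamic kinetic resolution of the racemising isoflavanone. This should give the cis alcohol (3R,4R)-3-[5-(tert-butyldimethylsilyloxy)-2,2-dimethyl-2H-chromen-6-yl]-5-methoxy-7-(triisopropylsilyloxy)chroman-4-ol F3. Dess–Martin periodinane buffered with NaHCO3 (CH2Cl2, 0 °C) then restores the ketone without touching C3 and delivers 16.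

Step 8. The Lewis acid may erode the C3 configuration through boron-assisted enolisation, or ionise or hydrochlorinate the chromene, during the ether cleavage. The fallback sets out from 14 and returns at 19; it moves the ether cleavage ahead of the stereocentre and makes the end game fluoride only. 14 is mono-demethylated (BCl3 at −78 °C, or MgI2·OEt2 in toluene if the chromene is the weak point) to the monophenol 2-[5-(tert-butyldimethylsilyloxy)-2,2-dimethyl-2H-chromen-6-yl]-1-[2-hydroxy-6-methoxy-4-(triisopropylsilyloxy)phenyl]ethanone F1. Silylation (TBSOTf, 2,6-lutidine, CH2Cl2) should give 2-[5-(tert-butyldimethylsilyloxy)-2,2-dimethyl-2H-chromen-6-yl]-1-[2-(tert-butyldimethylsilyloxy)-6-methoxy-4-(triisopropylsilyloxy)phenyl]ethanone F4. Diazo transfer as in step 6 should give 2-diazo-2-[5-(tert-butyldimethylsilyloxy)-2,2-dimethyl-2H-chromen-6-yl]-1-[2-(tert-butyldimethylsilyloxy)-6-methoxy-4-(triisopropylsilyloxy)phenyl]ethanone F5. The Rh2(S-PTTL)4 insertion of step 7, now into the single remaining methoxy group, should give (R)-5-(tert-butyldimethylsilyloxy)-3-[5-(tert-butyldimethylsilyloxy)-2,2-dimethyl-2H-chromen-6-yl]-7-(triisopropylsilyloxy)chroman-4-one F6. The silyloxy oxygen next to the carbonyl is conjugated and hindered, so it should not compete for the carbene, though this variant gives up the two-fold equivalence of the insertion sites. Bu4NF/AcOH then removes all three silyl groups to give 19.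

Step 5. The hindered, basic aryllithium may take a proton from the benzylic methylene of the amide instead of adding to its carbonyl, so that both partners are returned after work-up. The fallback sets out from 9 and returns at 14; it uses a faster-reacting electrophile and a less basic nucleophile. iBu2AlH (THF, −78 °C) should reduce 9 to 2-[5-(tert-butyldimethylsilyloxy)-2,2-dimethyl-2H-chromen-6-yl]acetaldehyde F7. Aryllithium 12 is transmetalated with anhydrous CeCl3 (THF, −78 °C) to [2,6-dimethoxy-4-(triisopropylsilyloxy)phenyl]cerium dichloride F8. Its addition to F7 should give rac-2-[5-(tert-butyldimethylsilyloxy)-2,2-dimethyl-2H-chromen-6-yl]-1-[2,6-dimethoxy-4-(triisopropylsilyloxy)phenyl]ethanol F9. Dess–Martin periodinane with NaHCO3 (CH2Cl2, 0 °C) then oxidises the acid-sensitive benzylic alcohol to 14.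

**Further compounds**

F1 | step 7 | 2-[5-(tert-butyldimethylsilyloxy)-2,2-dimethyl-2H-chromen-6-yl]-1-[2-hydroxy-6-methoxy-4-(triisopropylsilyloxy)phenyl]ethanone | CC1(C)C=Cc2c(O1)ccc(CC(=O)c3c(O)cc(O[Si](C(C)C)(C(C)C)C(C)C)cc3OC)c2O[Si](C)(C)C(C)(C)C
F2 | step 7 | 3-[5-(tert-butyldimethylsilyloxy)-2,2-dimethyl-2H-chromen-6-yl]-5-methoxy-7-(triisopropylsilyloxy)-4H-chromen-4-one | CC1(C)C=Cc2c(ccc(C3=COc4cc(O[Si](C(C)C)(C(C)C)C(C)C)cc(OC)c4C3=O)c2O[Si](C)(C)C(C)(C)C)O1
F3 | step 7 | (3R,4R)-3-[5-(tert-butyldimethylsilyloxy)-2,2-dimethyl-2H-chromen-6-yl]-5-methoxy-7-(triisopropylsilyloxy)chroman-4-ol | CC1(C)C=Cc2c(ccc([C@@H]3COc4cc(O[Si](C(C)C)(C(C)C)C(C)C)cc(OC)c4[C@@H]3O)c2O[Si](C)(C)C(C)(C)C)O1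
F4 | step 8 | 2-[5-(tert-butyldimethylsilyloxy)-2,2-dimethyl-2H-chromen-6-yl]-1-[2-(tert-butyldimethylsilyloxy)-6-methoxy-4-(triisopropylsilyloxy)phenyl]ethanone | CC1(C)C=Cc2c(O1)ccc(CC(=O)c3c(O[Si](C)(C)C(C)(C)C)cc(O[Si](C(C)C)(C(C)C)C(C)C)cc3OC)c2O[Si](C)(C)C(C)(C)C
F5 | step 8 | 2-diazo-2-[5-(tert-butyldimethylsilyloxy)-2,2-dimethyl-2H-chromen-6-yl]-1-[2-(tert-butyldimethylsilyloxy)-6-methoxy-4-(triisopropylsilyloxy)phenyl]ethanone | CC1(C)C=Cc2c(O1)ccc(C(=[N+]=[N-])C(=O)c3c(O[Si](C)(C)C(C)(C)C)cc(O[Si](C(C)C)(C(C)C)C(C)C)cc3OC)c2O[Si](C)(C)C(C)(C)C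
F6 | step 8 | (R)-5-(tert-butyldimethylsilyloxy)-3-[5-(tert-butyldimethylsilyloxy)-2,2-dimethyl-2H-chromen-6-yl]-7-(triisopropylsilyloxy)chroman-4-one | CC1(C)C=Cc2c(ccc([C@@H]3COc4cc(O[Si](C(C)C)(C(C)C)C(C)C)cc(O[Si](C)(C)C(C)(C)C)c4C3=O)c2O[Si](C)(C)C(C)(C)C)O1
F7 | step 5 | 2-[5-(tert-butyldimethylsilyloxy)-2,2-dimethyl-2H-chromen-6-yl]acetaldehyde | CC1(C)C=Cc2c(O1)ccc(CC=O)c2O[Si](C)(C)C(C)(C)C
F8 | step 5 | [2,6-dimethoxy-4-(triisopropylsilyloxy)phenyl]cerium dichloride | COc1cc(O[Si](C(C)C)(C(C)C)C(C)C)cc(OC)c1[Ce](Cl)Cl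
F9 | step 5 | rac-2-[5-(tert-butyldimethylsilyloxy)-2,2-dimethyl-2H-chromen-6-yl]-1-[2,6-dimethoxy-4-(triisopropylsilyloxy)phenyl]ethanol | CC1(C)C=Cc2c(O1)ccc(CC(O)c3c(OC)cc(O[Si](C(C)C)(C(C)C)C(C)C)cc3OC)c2O[Si](C)(C)C(C)(C)C
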